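**Plan**

Numbering follows chroman-2-one (O1, C2, C3, C4, C4a, C5–C8, C8a); ring A is the benzo ring, ring B the aryl group on C4, ring C the aryl group of the styryl unit.
Enabling feature: ring A is a 1,2,3,5-tetrasubstituted benzene with meta oxygens on C8a and C7 and hydrogens on C6 and C8, the pattern left when a vinylketene (C8a, C6, C5, C4a) joins a terminal oxygen-bearing alkyne (C8, C7).
Retrosynthesis: cut the lactone bond O1–C2, then ring A at C8–C8a, C6–C7 and C4a–C8a (to a 4-substituted 3-styrylcyclobut-2-enone plus triisopropylsilyloxyacetylene), then C5–styryl, then the four-membered ring (ketene plus ethoxyacetylene), then C4–ring B.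
Forward: ring B is joined to C4 on a six-membered lactone, the lactone is opened and oxidised to a glutaric half-ester, the cyclobutenone is built and given its styryl group, ring A arises in the benzannulation, and the lactone ring closes last.
Stereochemistry: the single stereocentre C4 (R) is set by (R)-BINAP in a rhodium-catalysed 1,4-addition and lies outside every later reacting π system; the (E)-alkene comes from ferulic acid with retention.

Key step: step 12

Assumption: the ring carbon of cyclobutenones 14, 21 and 22 is carried as a mixture of epimers, which is of no consequence because it becomes the sp2 carbon C4a.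

**Route**

Step 1
Reactants: 1 4-bromo-2-methoxyphenol
Product: 2 (4-bromo-2-methoxyphenoxy)(tert-butyl)dimethylsilane
Conditions: t-BuMe2SiCl, imidazole, DMF, rt
Reagents that add atoms: tert-butyldimethylsilyl chloride, CC(C)(C)[Si](C)(C)Cl
Why: Standard silylation of a phenol gives an ether that should survive organolithiums, acid chlorides and heat and that fluoride removes at the end.

Step 2
Reactants: 2 (4-bromo-2-methoxyphenoxy)(tert-butyl)dimethylsilane
Product: 5 [4-(tert-butyldimethylsilyloxy)-3-methoxyphenyl]boronic acid, via aryllithium 3 (not isolated), via lithium aryl(triisopropoxy)borate 4 (not isolated)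
Conditions: n-BuLi, THF, −78 °C; B(Oi-Pr)3, −78 °C to rt; 1 M HCl, 0 °C
Reagents that add atoms: triisopropyl borate, CC(C)OB(OC(C)C)OC(C)C; water, O
Why: Bromine–lithium exchange para to the silyloxy group (no silyl migration possible) followed by borylation and hydrolysis is the standard route to an arylboronic acid.

Step 3
Reactants: 5 [4-(tert-butyldimethylsilyloxy)-3-methoxyphenyl]boronic acid; 6 5,6-dihydro-2H-pyran-2-one
Product: 7 (R)-4-[4-(tert-butyldimethylsilyloxy)-3-methoxyphenyl]tetrahydro-2H-pyran-2-one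
Conditions: 5 (2.5 equiv), Rh(acac)(C2H4)2 (3 mol %), (R)-BINAP (3.3 mol %), 1,4-dioxane–H2O (10:1), 100 °C
Reagents that add atoms: none
Why: Hayashi–Miyaura asymmetric 1,4-addition to the cyclic cis-enoate, in which the (R)-BINAP–rhodium aryl complex should deliver ring B to the face that gives the (R)-lactone (the same sense as (R)-3-aryl ketones from 2-cyclohexenone), so this step sets C4 of the target.

Step 4
Reactants: 7 (R)-4-[4-(tert-butyldimethylsilyloxy)-3-methoxyphenyl]tetrahydro-2H-pyran-2-one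
Product: 8 methyl (R)-3-[4-(tert-butyldimethylsilyloxy)-3-methoxyphenyl]-5-hydroxypentanoate
Conditions: MeOH (0.05 M), camphorsulfonic acid (10 mol %), rt; solid NaHCO3, concentrate cold
Reagents that add atoms: methanol, CO
Why: Acid-catalysed methanolysis of a δ-lactone in dilute methanol should favour the open hydroxy ester, and neutralising before concentration prevents reclosure; the aryl silyl ether tolerates the mild acid.

Step 5
Reactants: 8 methyl (R)-3-[4-(tert-butyldimethylsilyloxy)-3-methoxyphenyl]-5-hydroxypentanoate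
Product: 10 (R)-3-[4-(tert-butyldimethylsilyloxy)-3-methoxyphenyl]-5-methoxy-5-oxopentanoic acid, via aldehyde 9 (not isolated)
Conditions: 2,2,6,6-tetramethylpiperidin-1-oxyl (TEMPO, 20 mol %), PhI(OAc)2 (2.2 equiv), MeCN–H2O (1:1), rt
Reagents that add atoms: water, O
Why: Oxoammonium-catalysed oxidation of a primary alcohol through the aldehyde hydrate gives the acid without touching the ester, the silyl ether or the stereocentre, and yields a glutaric half-ester with differentiated arms.

Step 6
Reactants: 10 (R)-3-[4-(tert-butyldimethylsilyloxy)-3-methoxyphenyl]-5-methoxy-5-oxopentanoic acid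
Product: 11 methyl (S)-3-[4-(tert-butyldimethylsilyloxy)-3-methoxyphenyl]-5-chloro-5-oxopentanoate
Conditions: (COCl)2 (1.5 equiv), DMF (cat.), CH2Cl2, 0 °C to rt; evaporate, use crude
Reagents that add atoms: oxalyl chloride, O=C(Cl)C(=O)Cl
Why: Vilsmeier-type chlorination of the acid under conditions an aryl silyl ether tolerates; the descriptor changes only through the priority rules.

Step 7
Reactants: 11 methyl (S)-3-[4-(tert-butyldimethylsilyloxy)-3-methoxyphenyl]-5-chloro-5-oxopentanoate; 12 ethoxyacetylene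
Product: 14 methyl (3S)-3-[4-(tert-butyldimethylsilyloxy)-3-methoxyphenyl]-3-(2-ethoxy-4-oxocyclobut-2-en-1-yl)propanoate (epimers at the ring carbon), via ketene 13 (not isolated)
Conditions: 12 (3 equiv), Et3N (1.2 equiv), Et2O, slow addition of 11, 0 °C to rt
Reagents that add atoms: none
Why: Dehydrochlorination gives the monoalkylketene, which undergoes the known [2+2] cycloaddition with the electron-rich alkoxyalkyne (ketene carbon to the alkyne CH, α-carbon to the ethoxy-bearing carbon); excess alkyne and slow addition suppress ketene dimerisation.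

Step 8
Reactants: 15 ferulic acid, (E)-3-(4-hydroxy-3-methoxyphenyl)prop-2-enoic acid
Product: 17 (E)-3-[4-(tert-butyldimethylsilyloxy)-3-methoxyphenyl]prop-2-enoic acid, via silyl ester 16 (not isolated)
Conditions: t-BuMe2SiCl (2.5 equiv), imidazole, DMF, rt; then AcOH–THF–H2O, rt
Reagents that add atoms: tert-butyldimethylsilyl chloride, CC(C)(C)[Si](C)(C)Cl
Why: Bis-silylation followed by selective hydrolysis of the far more labile silyl ester is the usual way to protect only the phenol of a hydroxycinnamic acid.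

Step 9
Reactants: 17 (E)-3-[4-(tert-butyldimethylsilyloxy)-3-methoxyphenyl]prop-2-enoic acid
Product: 18 (E)-[4-(2-bromoethenyl)-2-methoxyphenoxy](tert-butyl)dimethylsilane
Conditions: N-bromosuccinimide (1.05 equiv), LiOAc (10 mol %), MeCN–H2O (97:3), rt
Reagents that add atoms: N-bromosuccinimide, O=C1CCC(=O)N1Br
Why: Catalytic Hunsdiecker-type bromodecarboxylation, which is fastest for electron-rich cinnamates and should give the (E)-β-bromostyrene.

Step 10
Reactants: 18 (E)-[4-(2-bromoethenyl)-2-methoxyphenoxy](tert-butyl)dimethylsilane; 14 methyl (3S)-3-[4-(tert-butyldimethylsilyloxy)-3-methoxyphenyl]-3-(2-ethoxy-4-oxocyclobut-2-en-1-yl)propanoate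
Product: 22 methyl (3S)-3-[4-(tert-butyldimethylsilyloxy)-3-methoxyphenyl]-3-{2-[(E)-2-[4-(tert-butyldimethylsilyloxy)-3-methoxyphenyl]ethenyl]-4-oxocyclobut-2-en-1-yl}propanoate (epimers at the ring carbon), via styryllithium 19 (not isolated), via alkenylcerium dichloride 20 (not isolated), via tertiary carbinol 21 (not isolated)
Conditions: 18 (1.3 equiv), t-BuLi (2.6 equiv), Et2O, −78 °C; anhydrous CeCl3, THF, −78 °C; 14, −78 °C; 1 M HCl, THF, 0 °C
Reagents that add atoms: water, O
Why: Bromine–lithium exchange with retention, then 1,2-addition of the less basic organocerium reagent to the vinylogous-ester carbonyl in preference to the methyl ester, and acid-induced allylic transposition with loss of ethanol, the standard route from 3-alkoxycyclobutenones to 3-substituted cyclobutenones.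

Step 11
Reactants: 23 acetylene
Product: 26 (ethynyloxy)tri(propan-2-yl)silane (triisopropylsilyloxyacetylene), via lithium acetylide 24 (not isolated), via lithium ethynolate 25 (not isolated)
Conditions: excess 23, n-BuLi, THF, −78 °C; LiOOt-Bu (from t-BuOOH and n-BuLi, THF, −78 °C), −78 to −20 °C; i-Pr3SiOTf, −78 to 0 °C
Reagents that add atoms: tert-butyl hydroperoxide, CC(C)(C)OO; triisopropylsilyl trifluoromethanesulfonate, CC(C)[Si](C(C)C)(C(C)C)OS(=O)(=O)C(F)(F)F
Why: Oxidation of a lithium acetylide by lithium tert-butyl peroxide to the ynolate and O-silylation with a bulky silyl triflate is the one-flask route to triisopropylsilyl ynol ethers, applied here to the parent acetylide.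

Step 12
Reactants: 22 methyl (3S)-3-[4-(tert-butyldimethylsilyloxy)-3-methoxyphenyl]-3-{2-[(E)-2-[4-(tert-butyldimethylsilyloxy)-3-methoxyphenyl]ethenyl]-4-oxocyclobut-2-en-1-yl}propanoate; 26 (ethynyloxy)tri(propan-2-yl)silane
Product: 31 methyl (3R)-3-[4-(tert-butyldimethylsilyloxy)-3-methoxyphenyl]-3-{2-[(E)-2-[4-(tert-butyldimethylsilyloxy)-3-methoxyphenyl]ethenyl]-6-hydroxy-4-(triisopropylsilyloxy)phenyl}propanoate, via vinylketene 27 (not isolated), via vinylcyclobutenone 28 (not isolated), via dienylketene 29 (not isolated), via cyclohexadienone 30 (not isolated)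
Conditions: 26 (2 equiv), toluene (0.1 M), 80 °C then 110 °C, sealed tube, argon
Reagents that add atoms: none
Why: On heating, 22 opens by 4π electrocyclic ring opening to vinylketene 27 (C8a, C6, C5, C4a) with the C4 side chain rotating outward, the ketene C=C adds 26 in a [2+2] cycloaddition (bonds C8–C8a and C6–C7) to give 28, and 28 reopens to dienylketene 29. Ring A then closes by 6π electrocyclization (bond C4a–C8a) to cyclohexadienone 30, which tautomerizes to phenol 31; this is the Danheiser benzannulation of a cyclobutenone with a siloxyalkyne, the established route to resorcinol monosilyl ethers. No stereocentre is created: the ring carbon of 22 becomes sp2, and the C4 centre has no acidic hydrogen and lies outside the π system, while outward rotation keeps its hydrogen away from the ketene carbon so that a 1,5-hydrogen shift cannot erase it. The step needs regioselectivity in the ketene–alkyne cycloaddition, and the polarisation of 26 secures it: the unsubstituted nucleophilic carbon bonds to the electrophilic ketene carbon C8a and the oxygen-bearing carbon to C6, which places the silyloxy group on C7, meta to the new hydroxyl on C8a. Because the ketene α-carbon and the alkyne terminus are unsubstituted, C6 and C8 end as aromatic CH, and the excess of 26 limits acylation of the product phenol by ketene intermediates.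

Step 13
Reactants: 31 methyl (3R)-3-[4-(tert-butyldimethylsilyloxy)-3-methoxyphenyl]-3-{2-[(E)-2-[4-(tert-butyldimethylsilyloxy)-3-methoxyphenyl]ethenyl]-6-hydroxy-4-(triisopropylsilyloxy)phenyl}propanoate
Product: 32 methyl (3R)-3-{2,4-dihydroxy-6-[(E)-2-(4-hydroxy-3-methoxyphenyl)ethenyl]phenyl}-3-(4-hydroxy-3-methoxyphenyl)propanoate
Conditions: Bu4NF (3.5 equiv), AcOH (3.5 equiv), THF, 0 °C, argon
Reagents that add atoms: none
Why: Fluoride cleaves all three aryl silyl ethers rapidly, and the acetic acid buffer keeps the electron-rich hydroxystilbene from standing as air-sensitive phenoxide.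

Step 14
Reactants: 32 methyl (3R)-3-{2,4-dihydroxy-6-[(E)-2-(4-hydroxy-3-methoxyphenyl)ethenyl]phenyl}-3-(4-hydroxy-3-methoxyphenyl)propanoate
Product: 33 (4R)-7-hydroxy-4-(4-hydroxy-3-methoxyphenyl)-5-[(E)-2-(4-hydroxy-3-methoxyphenyl)ethenyl]chroman-2-one
Conditions: p-TsOH·H2O (10 mol %), toluene–MeCN, 60 °C, 4 Å molecular sieves
Reagents that add atoms: none
Why: Acid-catalysed lactonisation of the C8a hydroxyl onto the methyl ester forms the six-membered ring (only the ortho hydroxyl can reach), and mild acid at moderate temperature should leave the doubly benzylic C4 centre and the stilbene untouched.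

**Compound list**

1 | 4-bromo-2-methoxyphenol | COc1cc(Br)ccc1O | starting material
2 | (4-bromo-2-methoxyphenoxy)(tert-butyl)dimethylsilane | COc1cc(Br)ccc1O[Si](C)(C)C(C)(C)C | intermediate
3 | [4-(tert-butyldimethylsilyloxy)-3-methoxyphenyl]lithium | COc1cc([Li])ccc1O[Si](C)(C)C(C)(C)C | intermediate
4 | lithium [4-(tert-butyldimethylsilyloxy)-3-methoxyphenyl]triisopropoxyborate | [Li+].COc1cc([B-](OC(C)C)(OC(C)C)OC(C)C)ccc1O[Si](C)(C)C(C)(C)C | intermediate
5 | [4-(tert-butyldimethylsilyloxy)-3-methoxyphenyl]boronic acid | COc1cc(B(O)O)ccc1O[Si](C)(C)C(C)(C)C | intermediate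
6 | 5,6-dihydro-2H-pyran-2-one | O=C1C=CCCO1 | starting material
7 | (R)-4-[4-(tert-butyldimethylsilyloxy)-3-methoxyphenyl]tetrahydro-2H-pyran-2-one | O=C1C[C@H](c2ccc(O[Si](C)(C)C(C)(C)C)c(OC)c2)CCO1 | intermediate
8 | methyl (R)-3-[4-(tert-butyldimethylsilyloxy)-3-methoxyphenyl]-5-hydroxypentanoate | COC(=O)C[C@H](c1ccc(O[Si](C)(C)C(C)(C)C)c(OC)c1)CCO | intermediate
9 | methyl (R)-3-[4-(tert-butyldimethylsilyloxy)-3-methoxyphenyl]-5-oxopentanoate | COC(=O)C[C@H](c1ccc(O[Si](C)(C)C(C)(C)C)c(OC)c1)CC=O | intermediate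
10 | (R)-3-[4-(tert-butyldimethylsilyloxy)-3-methoxyphenyl]-5-methoxy-5-oxopentanoic acid | COC(=O)C[C@H](c1ccc(O[Si](C)(C)C(C)(C)C)c(OC)c1)CC(=O)O | intermediate
11 | methyl (S)-3-[4-(tert-butyldimethylsilyloxy)-3-methoxyphenyl]-5-chloro-5-oxopentanoate | COC(=O)C[C@H](c1ccc(O[Si](C)(C)C(C)(C)C)c(OC)c1)CC(=O)Cl | intermediate
12 | ethoxyacetylene | CCOC#C | starting material
13 | methyl (S)-3-[4-(tert-butyldimethylsilyloxy)-3-methoxyphenyl]-5-oxopent-4-enoate (ketene) | COC(=O)C[C@H](c1ccc(O[Si](C)(C)C(C)(C)C)c(OC)c1)C=C=O | intermediate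
14 | methyl (3S)-3-[4-(tert-butyldimethylsilyloxy)-3-methoxyphenyl]-3-(2-ethoxy-4-oxocyclobut-2-en-1-yl)propanoate, epimers at the ring carbon | COC(=O)C[C@H](c1ccc(O[Si](C)(C)C(C)(C)C)c(OC)c1)C1C(OCC)=CC1=O | intermediate
15 | ferulic acid | COc1cc(/C=C/C(=O)O)ccc1O | starting material
16 | tert-butyldimethylsilyl (E)-3-[4-(tert-butyldimethylsilyloxy)-3-methoxyphenyl]prop-2-enoate | COc1cc(/C=C/C(=O)O[Si](C)(C)C(C)(C)C)ccc1O[Si](C)(C)C(C)(C)C | intermediate
17 | (E)-3-[4-(tert-butyldimethylsilyloxy)-3-methoxyphenyl]prop-2-enoic acid | COc1cc(/C=C/C(=O)O)ccc1O[Si](C)(C)C(C)(C)C | intermediate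
18 | (E)-[4-(2-bromoethenyl)-2-methoxyphenoxy](tert-butyl)dimethylsilane | COc1cc(/C=C/Br)ccc1O[Si](C)(C)C(C)(C)C | intermediate
19 | (E)-2-[4-(tert-butyldimethylsilyloxy)-3-methoxyphenyl]ethenyllithium | COc1cc(/C=C/[Li])ccc1O[Si](C)(C)C(C)(C)C | intermediate
20 | (E)-2-[4-(tert-butyldimethylsilyloxy)-3-methoxyphenyl]ethenylcerium dichloride | COc1cc(/C=C/[Ce](Cl)Cl)ccc1O[Si](C)(C)C(C)(C)C | intermediate
21 | methyl (3S)-3-[4-(tert-butyldimethylsilyloxy)-3-methoxyphenyl]-3-{4-[(E)-2-[4-(tert-butyldimethylsilyloxy)-3-methoxyphenyl]ethenyl]-2-ethoxy-4-hydroxycyclobut-2-en-1-yl}propanoate, ring stereocentres unassigned | COC(=O)C[C@H](c1ccc(O[Si](C)(C)C(C)(C)C)c(OC)c1)C1C(OCC)=CC1(O)/C=C/c1ccc(O[Si](C)(C)C(C)(C)C)c(OC)c1 | intermediate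
22 | methyl (3S)-3-[4-(tert-butyldimethylsilyloxy)-3-methoxyphenyl]-3-{2-[(E)-2-[4-(tert-butyldimethylsilyloxy)-3-methoxyphenyl]ethenyl]-4-oxocyclobut-2-en-1-yl}propanoate, epimers at the ring carbon | O=C1C=C(/C=C/c2ccc(O[Si](C)(C)C(C)(C)C)c(OC)c2)C1[C@@H](c1ccc(O[Si](C)(C)C(C)(C)C)c(OC)c1)CC(=O)OC | intermediate
23 | acetylene | C#C | starting material
24 | lithium acetylide | [Li]C#C | intermediate
25 | lithium ethynolate | [Li]OC#C | intermediate
26 | (ethynyloxy)tri(propan-2-yl)silane | C#CO[Si](C(C)C)(C(C)C)C(C)C | intermediate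
27 | vinylketene from ring opening of 22, side chain trans to the ketene-bearing carbon, (S) at the stereocentre | O=C=C/C(/C=C/c1ccc(O[Si](C)(C)C(C)(C)C)c(OC)c1)=C/[C@@H](c1ccc(O[Si](C)(C)C(C)(C)C)c(OC)c1)CC(=O)OC | intermediate
28 | 4-dienyl-3-(triisopropylsilyloxy)cyclobut-2-enone from 27 and 26, ring carbon unassigned | O=C1C=C(O[Si](C(C)C)(C(C)C)C(C)C)C1/C(/C=C/c1ccc(O[Si](C)(C)C(C)(C)C)c(OC)c1)=C/[C@@H](c1ccc(O[Si](C)(C)C(C)(C)C)c(OC)c1)CC(=O)OC | intermediate
29 | dienylketene from ring opening of 28, central alkene cis | O=C=C/C(O[Si](C(C)C)(C(C)C)C(C)C)=C\C(\C=C\c1ccc(O[Si](C)(C)C(C)(C)C)c(OC)c1)=C\[C@@H](c1ccc(O[Si](C)(C)C(C)(C)C)c(OC)c1)CC(=O)OC | intermediate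
30 | 6-substituted 3-(triisopropylsilyloxy)-5-styrylcyclohexa-2,4-dienone, ring carbon unassigned | O=C1C=C(O[Si](C(C)C)(C(C)C)C(C)C)C=C(/C=C/c2ccc(O[Si](C)(C)C(C)(C)C)c(OC)c2)C1[C@@H](c1ccc(O[Si](C)(C)C(C)(C)C)c(OC)c1)CC(=O)OC | intermediate
31 | methyl (3R)-3-[4-(tert-butyldimethylsilyloxy)-3-methoxyphenyl]-3-{2-[(E)-2-[4-(tert-butyldimethylsilyloxy)-3-methoxyphenyl]ethenyl]-6-hydroxy-4-(triisopropylsilyloxy)phenyl}propanoate | Oc1cc(O[Si](C(C)C)(C(C)C)C(C)C)cc(/C=C/c2ccc(O[Si](C)(C)C(C)(C)C)c(OC)c2)c1[C@@H](c1ccc(O[Si](C)(C)C(C)(C)C)c(OC)c1)CC(=O)OC | intermediate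
32 | methyl (3R)-3-{2,4-dihydroxy-6-[(E)-2-(4-hydroxy-3-methoxyphenyl)ethenyl]phenyl}-3-(4-hydroxy-3-methoxyphenyl)propanoate | Oc1cc(O)cc(/C=C/c2ccc(O)c(OC)c2)c1[C@@H](c1ccc(O)c(OC)c1)CC(=O)OC | intermediate
33 | (4R)-7-hydroxy-4-(4-hydroxy-3-methoxyphenyl)-5-[(E)-2-(4-hydroxy-3-methoxyphenyl)ethenyl]chroman-2-one | COc1cc(/C=C/c2cc(O)cc3c2[C@@H](c2ccc(O)c(OC)c2)CC(=O)O3)ccc1O | target

**Count and risks**

Total step count: 14. Longest linear sequence: 11 steps (steps 1–7, 10, 12, 13, 14, from 4-bromo-2-methoxyphenol).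

Step 11 (most likely to fail). Monolithium acetylide may disproportionate to the insoluble dilithium salt before it is oxidised, and the unhindered ynolate 25 may be silylated on carbon to give a silylketene in place of 26. The fallback replaces the silyl ynol ether by an alkyl ynol ether whose alkyl group fluoride also removes; it sets out from cyclobutenone 22 and comes back at triphenol ester 32. Sodium 2-(trimethylsilyl)ethoxide (NaH, THF) adds to trichloroethylene to give (E)-[2-(1,2-dichloroethenyloxy)ethyl]trimethylsilane F1. n-BuLi (2.2 equiv, −78 °C) and then methanol convert it into [2-(ethynyloxy)ethyl]trimethylsilane F2. Benzannulation of 22 with F2 under the conditions of step 12 gives the 4-[2-(trimethylsilyl)ethoxy] analogue of phenol 31 F3. Bu4NF in DMF at 60 °C then removes both tert-butyldimethylsilyl groups and, by fluoride-induced β-elimination, the 2-(trimethylsilyl)ethyl group to give 32.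

Step 12. The ring opening of 22 needs a temperature at which the product phenol can be acylated by ketene intermediates and at which 26 can drift to the silylketene by a 1,3-silyl shift, so the cascade may end in oligomers. The fallback generates the same vinylketene at room temperature from an acid chloride and heats the cycloadduct on its own; it sets out from 22 and comes back at vinylcyclobutenone 28. Heating 22 in wet 1,4-dioxane at 80 °C traps vinylketene 27 with water as (3Z,5S)-5-[4-(tert-butyldimethylsilyloxy)-3-methoxyphenyl]-3-[(E)-2-[4-(tert-butyldimethylsilyloxy)-3-methoxyphenyl]ethenyl]-7-methoxy-7-oxohept-3-enoic acid F4. Oxalyl chloride converts it into the corresponding acid chloride F5. Et3N at room temperature in the presence of 26 regenerates 27 by dehydrochlorination, which adds 26 to give 28. Isolated 28 is then heated alone in toluene and should pass through 29 and 30 to 31.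

Step 10. The alkenylmetal, or the tertiary alkoxide it creates next to the side chain, may attack the methyl ester, and the bromine–lithium exchange may be incomplete. The fallback brings in the two styryl carbons as an acetylide, which does not attack esters at −78 °C, and sets the (E)-alkene afterwards; it sets out from 18 and 14 and comes back at 32. LiN(i-Pr)2 (2.2 equiv) dehydrobrominates 18 to lithium [4-(tert-butyldimethylsilyloxy)-3-methoxyphenyl]acetylide F6, which adds to the ring carbonyl of 14. Acid hydrolysis as in step 10 gives the 3-(arylethynyl) analogue of cyclobutenone 22 F7. Benzannulation with 26 as in step 12 gives the 5-(arylethynyl) analogue of phenol 31 F8. Ruthenium-catalysed trans-hydrosilylation ([Cp*Ru(MeCN)3]PF6, (EtO)3SiH, CH2Cl2) gives the (Z)-vinyl(triethoxy)silane F9, whose two regioisomers converge. Bu4NF with CuI replaces silicon by hydrogen with retention, which gives the (E)-alkene, and removes the three silyl ethers to reach 32.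

**Further compounds**

F1 | step 11 | (E)-[2-(1,2-dichloroethenyloxy)ethyl]trimethylsilane | Cl/C=C(/Cl)OCC[Si](C)(C)C
F2 | step 11 | [2-(ethynyloxy)ethyl]trimethylsilane | C#COCC[Si](C)(C)C
F3 | step 11 | methyl (3R)-3-[4-(tert-butyldimethylsilyloxy)-3-methoxyphenyl]-3-{2-[(E)-2-[4-(tert-butyldimethylsilyloxy)-3-methoxyphenyl]ethenyl]-6-hydroxy-4-[2-(trimethylsilyl)ethoxy]phenyl}propanoate | Oc1cc(OCC[Si](C)(C)C)cc(/C=C/c2ccc(O[Si](C)(C)C(C)(C)C)c(OC)c2)c1[C@@H](c1ccc(O[Si](C)(C)C(C)(C)C)c(OC)c1)CC(=O)OC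
F4 | step 12 | (3Z,5S)-5-[4-(tert-butyldimethylsilyloxy)-3-methoxyphenyl]-3-[(E)-2-[4-(tert-butyldimethylsilyloxy)-3-methoxyphenyl]ethenyl]-7-methoxy-7-oxohept-3-enoic acid | OC(=O)C/C(/C=C/c1ccc(O[Si](C)(C)C(C)(C)C)c(OC)c1)=C/[C@@H](c1ccc(O[Si](C)(C)C(C)(C)C)c(OC)c1)CC(=O)OC
F5 | step 12 | methyl (3S,4Z)-3-[4-(tert-butyldimethylsilyloxy)-3-methoxyphenyl]-5-[(E)-2-[4-(tert-butyldimethylsilyloxy)-3-methoxyphenyl]ethenyl]-7-chloro-7-oxohept-4-enoate | ClC(=O)C/C(/C=C/c1ccc(O[Si](C)(C)C(C)(C)C)c(OC)c1)=C/[C@@H](c1ccc(O[Si](C)(C)C(C)(C)C)c(OC)c1)CC(=O)OC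
F6 | step 10 | lithium [4-(tert-butyldimethylsilyloxy)-3-methoxyphenyl]acetylide | [Li]C#Cc1ccc(O[Si](C)(C)C(C)(C)C)c(OC)c1
F7 | step 10 | methyl (3S)-3-[4-(tert-butyldimethylsilyloxy)-3-methoxyphenyl]-3-{2-[[4-(tert-butyldimethylsilyloxy)-3-methoxyphenyl]ethynyl]-4-oxocyclobut-2-en-1-yl}propanoate | O=C1C=C(C#Cc2ccc(O[Si](C)(C)C(C)(C)C)c(OC)c2)C1[C@@H](c1ccc(O[Si](C)(C)C(C)(C)C)c(OC)c1)CC(=O)OC
F8 | step 10 | methyl (3R)-3-[4-(tert-butyldimethylsilyloxy)-3-methoxyphenyl]-3-{2-[[4-(tert-butyldimethylsilyloxy)-3-methoxyphenyl]ethynyl]-6-hydroxy-4-(triisopropylsilyloxy)phenyl}propanoate | Oc1cc(O[Si](C(C)C)(C(C)C)C(C)C)cc(C#Cc2ccc(O[Si](C)(C)C(C)(C)C)c(OC)c2)c1[C@@H](c1ccc(O[Si](C)(C)C(C)(C)C)c(OC)c1)CC(=O)OC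
F9 | step 10 | methyl (3R)-3-[4-(tert-butyldimethylsilyloxy)-3-methoxyphenyl]-3-{2-[(Z)-2-[4-(tert-butyldimethylsilyloxy)-3-methoxyphenyl]-2-(triethoxysilyl)ethenyl]-6-hydroxy-4-(triisopropylsilyloxy)phenyl}propanoate (one of two regioisomers) | Oc1cc(O[Si](C(C)C)(C(C)C)C(C)C)cc(/C=C(/c2ccc(O[Si](C)(C)C(C)(C)C)c(OC)c2)[Si](OCC)(OCC)OCC)c1[C@@H](c1ccc(O[Si](C)(C)C(C)(C)C)c(OC)c1)CC(=O)OC
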